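**Strategy**

Ring C is cut at C13–C14. These carbons lie α to the two aldehyde-level carbons, acetal C16 and formyl C15, so the target hides a 1,4-dicarbonyl array across ring C that no polar aldol-type step can make. One anodic oxidation of a bis(enol ether) in methanol forges this like-polarity bond, closes ring C onto the oxolane that already links C11 and C13, sets C13 and C14, and delivers C15 and C16 as acetals. The precursor is a sclareolide-derived rings A/B decalin whose C8 carries the β-CH2O-isovalerate and an α-(2-methoxyvinyl) arm and whose C9 carries an (S)-2,3-dihydrofuran-2-yl group.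

Key step: step 15

Remark (numbering): C1–C10 are rings A and B, C11 sits on C9, C17 is the CH2–O carbon on C8 (it is C12 in the drimane names of compounds 3–10), C14–C15 is the two-carbon arm on C8, and C12, C13, C16 are the carbons added at C11; β is the face of the C10 methyl.

Assumption: lactols 2 and 23 are handled as anomeric mixtures and enol ether 21 as an E/Z mixture; their SMILES leave these elements open because the following step erases them.

**Route**

Step 1
Reactants: 1 (+)-sclareolide
Product: 2 sclareolide lactol (12-hemiacetal)
Conditions: i-Bu2AlH (1.1 equiv), CH2Cl2, −78 °C; aq. KNaC4H4O6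
Reagents that add atoms: none
Why: Partial hydride reduction of the γ-lactone stops at the tetrahedral aluminate at −78 °C and gives the lactol on work-up, with no stereocentre of the decalin touched.

Step 2
Reactants: 2 sclareolide lactol
Product: 3 11-iodo-driman-8α-yl formate
Conditions: PhI(OAc)2, I2, CH2Cl2, hν (visible), rt
Reagents that add atoms: iodine, II
Why: Hypoiodite formation and alkoxy-radical β-fragmentation cleave C11–C12, the primary C11 radical is trapped by iodine, and the excised carbon stays as the formate on the untouched 8α oxygen.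

Step 3
Reactants: 3 11-iodo-driman-8α-yl formate
Product: 4 drim-9(11)-en-8α-yl formate
Conditions: AgF, pyridine, rt
Reagents that add atoms: none
Why: Silver-assisted E2 dehydroiodination can only use the C9 hydrogen, so the exocyclic C9=C11 alkene forms regiospecifically and the tertiary formate survives.

Step 4
Reactants: 4 drim-9(11)-en-8α-yl formate
Product: 5 drim-9(11)-en-8α-ol
Conditions: K2CO3 (cat.), MeOH, rt
Reagents that add atoms: none
Why: Base-catalysed methanolysis (transesterification) removes the formate and leaves the tertiary allylic alcohol with its C8 configuration.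

Step 5
Reactants: 5 drim-9(11)-en-8α-ol
Product: 6 drima-8(12),9(11)-diene
Conditions: Burgess reagent (MeO2CNSO2NEt3), PhMe, 50 °C
Reagents that add atoms: none
Why: Burgess dehydration is a syn elimination, and the sulfamate on the equatorial 8α oxygen is syn-periplanar only to hydrogens of the freely rotating C12 methyl, so the exocyclic s-cis diene is expected (a transoid 7,9(11)-diene could not react in step 6).

Step 6
Reactants: 6 drima-8(12),9(11)-diene
Product: 8 drim-8-ene-11,12-diol, via endoperoxide 7 (not isolated)
Conditions: O2, hν (white LED), tetraphenylporphyrin (cat.), CH2Cl2, 0 °C; then Zn, AcOH, 0 °C to rt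
Reagents that add atoms: dioxygen, O=O
Why: Singlet-oxygen [4+2] cycloaddition to the locked s-cis diene puts oxygen on C11 and C12 and moves the alkene to C8=C9, and zinc in acetic acid cleaves the O–O bond reductively to the (Z)-2-ene-1,4-diol, with no stereocentre created.

Step 7
Reactants: 8 drim-8-ene-11,12-diol; 9 isovaleryl chloride
Product: 10 11-hydroxydrim-8-en-12-yl 3-methylbutanoate (O-17 monoester)
Conditions: 9 (1.05 equiv), 2,4,6-collidine, CH2Cl2, −78 to −40 °C
Reagents that add atoms: isovaleryl chloride, CC(C)CC(Cl)=O
Why: Sterically controlled monoacylation with an acyl chloride and collidine at low temperature should favour the C17 hydroxyl, which is flanked only by C7H2, over the C11 hydroxyl, which is shielded by quaternary C10 and its axial methyl.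

Step 8
Reactants: 10 O-17 monoester; 11 n-butyl vinyl ether
Product: 13 C15 aldehyde with quaternary C8 and C9=C11 methylene, via vinyl ether 12 (not isolated)
Conditions: Pd(OCOCF3)2 (5 mol %), 4,7-diphenyl-1,10-phenanthroline (5 mol %), Et3N, 11 (solvent), 75 °C; evaporate; then decane, 160 °C (sealed tube)
Reagents that add atoms: n-butyl vinyl ether, C=COCCCC
Why: Palladium-catalysed transfer vinylation of the C11 hydroxyl is followed by the aliphatic Claisen rearrangement, whose chair-like [3,3] shift delivers C14 to C8 on the α face, anti to the axial C10 methyl, so that C17 ends β and the alkene moves to C9=C11.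

Step 9
Reactants: 13 C15 aldehyde
Product: 14 C15 dimethyl acetal
Conditions: HC(OMe)3, MeOH, PPTS (cat.), rt
Reagents that add atoms: trimethyl orthoformate, COC(OC)OC; methanol, CO
Why: Acid-catalysed acetalisation with orthoformate as water scavenger masks C15 at the aldehyde level, and the ester and the 1,1-disubstituted alkene are inert to pyridinium tosylate.

Step 10
Reactants: 14 C15 dimethyl acetal
Product: 16 C11 primary alcohol (9α-H), via alkylborane 15 (not isolated)
Conditions: BH3·THF (1.5 equiv), THF, 0 °C to rt; then 30% H2O2, NaH2PO4/Na2HPO4 buffer (pH 7), 0 °C to rt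
Reagents that add atoms: hydrogen peroxide, OO
Why: Hydroboration–oxidation places boron on C11 and hydrogen on C9 from the α face, because the axial C10 methyl and the axial C17 arm block the β face, which sets 9α-H; the alkene reacts with borane far faster than the ester, and the neutral oxidation avoids acyl migration.

Step 11
Reactants: 16 C11 primary alcohol
Product: 17 C11 aldehyde
Conditions: Dess–Martin periodinane, NaHCO3, CH2Cl2, 0 °C to rt
Reagents that add atoms: none
Why: Buffered Dess–Martin oxidation gives the aldehyde without acid, so the acetal is not exchanged by the neighbouring hydroxyl and the equatorial C9 configuration is kept.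

Step 12
Reactants: 17 C11 aldehyde; 18 allenylboronic acid pinacol ester
Product: 19 (11S)-homopropargylic alcohol
Conditions: 18 (1.5 equiv), (S)-TRIP phosphoric acid (10 mol %), 4 Å MS, cyclohexane/PhMe, 0 °C to rt; aq. NaHCO3
Reagents that add atoms: allenylboronic acid pinacol ester, C=C=CB1OC(C)(C)C(C)(C)O1
Why: Chiral phosphoric acid-catalysed allenylboration (SE2′ addition through a closed six-membered transition state) gives the homopropargylic alcohol, and the catalyst antipode that directs the boronate to the Si face sets 11S, since the aldehyde flanked by two quaternary carbons has little bias of its own.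

Step 13
Reactants: 19 (11S)-homopropargylic alcohol
Product: 20 (11S)-2,3-dihydrofuran with C15 dimethyl acetal
Conditions: Mo(CO)6 (25 mol %), Et3N, Et2O, hν (350 nm); then 19, rt
Reagents that add atoms: none
Why: Molybdenum-catalysed alkynol cycloisomerisation proceeds through a metal vinylidene to which the C11 hydroxyl adds at C16, and protonation releases the endocyclic enol ether without touching the C11 centre.

Step 14
Reactants: 20 dihydrofuran dimethyl acetal
Product: 21 dihydrofuran methyl enol ether (key-step precursor)
Conditions: TMSOTf (1.3 equiv), i-Pr2NEt (3 equiv), CH2Cl2, −20 °C to rt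
Reagents that add atoms: none
Why: Silyl triflate/amine elimination of methanol from the acetal (acetal-to-enol ether conversion) gives the methyl enol ether as an E/Z mixture, the excess amine deprotonating C14 faster than an enol ether can add to the oxocarbenium ion, as it must for the product in any such elimination.

Step 15
Reactants: 21 dihydrofuran methyl enol ether
Product: 22 ring C bis-acetal (C16 methyl acetal and C15 dimethyl acetal)
Conditions: reticulated vitreous carbon anode, Pt cathode, undivided cell, 0.1 M LiClO4, MeOH/THF (3:7), 2,6-lutidine (6 equiv), constant current 8 mA, 2.2 F/mol, rt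
Reagents that add atoms: methanol, CO
Why: Anodic removal of one electron from either enol ether gives a radical cation, the β-carbon of the other enol ether bonds to its β-carbon (C13 to C14), a second electron is lost and methanol captures the two oxocarbenium ions at C16 and C15; the closest known reaction type is the intramolecular anodic coupling of two enol ethers to 1,4-bis-acetals (anodic olefin coupling). Ring C closes in a 6-exo-trig mode, with both oxygen-bearing carbons C15 and C16 left outside the new carbocycle. C13 is controlled by the tether, since the 11S centre from step 12 and the C9–C11 anchor let C14 reach only the dihydrofuran face that leaves the O–C16 bridge cis to the C11–O bond. C14 is controlled by a chair-like transition state with the C15 oxocarbenium arm equatorial (β), and a minor α-epimer would be levelled through the enol of the aldehyde in step 16. C16 takes methanol on the exo side, away from the axial C17 arm, and is reset in step 17. The step needs oxidation of the two enol ethers only, which their low oxidation potential relative to the ester and the product acetals secures, and 2,6-lutidine prevents acid-catalysed addition of methanol to either enol ether, while the E/Z mixture converges because C15 ends non-stereogenic.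

Step 16
Reactants: 22 ring C bis-acetal
Product: 23 C16 lactol C15 aldehyde
Conditions: 1 M aq. HCl/THF (1:2), rt
Reagents that add atoms: water, O
Why: Acid-catalysed acetal hydrolysis frees the C15 aldehyde and the C16 lactol while the hindered isovalerate survives, and C14 keeps or reaches the equatorial formyl arrangement through its enol.

Step 17
Reactants: 23 C16 lactol C15 aldehyde
Product: 24 target (CNP0331370.1)
Conditions: Ac2O, pyridine, DMAP (cat.), CH2Cl2, 0 °C
Reagents that add atoms: acetic anhydride, CC(=O)OC(C)=O
Why: Acylation of the lactol, the only hydroxyl present, gives the acetal acetate; the anomers interconvert through the open hydroxy aldehyde and the exo hydroxyl, turned away from the axial C17 arm, is acylated, which gives the C16 configuration of the target.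

**Compound list**

1 | (+)-sclareolide | CC1(CCC[C@]2([C@H]1CC[C@@]3([C@@H]2CC(=O)O3)C)C)C | starting material
2 | sclareolide lactol (12-hemiacetal, anomeric mixture) | CC1(CCC[C@]2([C@H]1CC[C@@]3([C@@H]2CC(O)O3)C)C)C | intermediate
3 | 11-iodo-driman-8α-yl formate (9α-H) | CC1(CCC[C@]2([C@H]1CC[C@@](OC=O)([C@@H]2CI)C)C)C | intermediate
4 | drim-9(11)-en-8α-yl formate | CC1(CCC[C@]2([C@H]1CC[C@@](OC=O)(C2=C)C)C)C | intermediate
5 | drim-9(11)-en-8α-ol | CC1(CCC[C@]2([C@H]1CC[C@@](O)(C2=C)C)C)C | intermediate
6 | drima-8(12),9(11)-diene | CC1(CCC[C@]2([C@H]1CCC(=C)C2=C)C)C | intermediate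
7 | 11,12-epidioxydrim-8-ene (endoperoxide) | CC1(CCC[C@]2([C@H]1CCC3=C2COOC3)C)C | intermediate
8 | drim-8-ene-11,12-diol | CC1(CCC[C@]2([C@H]1CCC(CO)=C2CO)C)C | intermediate
9 | isovaleryl chloride (3-methylbutanoyl chloride) | CC(C)CC(Cl)=O | starting material
10 | 11-hydroxydrim-8-en-12-yl 3-methylbutanoate (O-17 monoester, free C11–OH) | CC1(CCC[C@]2([C@H]1CCC(COC(=O)CC(C)C)=C2CO)C)C | intermediate
11 | n-butyl vinyl ether | C=COCCCC | starting material
12 | O-11 vinyl ether of 10 | CC1(CCC[C@]2([C@H]1CCC(COC(=O)CC(C)C)=C2COC=C)C)C | intermediate
13 | C15 aldehyde: C8 with β-CH2O-isovalerate (C17) and α-CH2CHO (C14–C15), C9=C11H2 | O=CC[C@]1(COC(=O)CC(C)C)CC[C@H]3C(C)(C)CCC[C@]3(C)C1=C | intermediate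
14 | C15 dimethyl acetal of 13 | COC(OC)C[C@]1(COC(=O)CC(C)C)CC[C@H]3C(C)(C)CCC[C@]3(C)C1=C | intermediate
15 | C11 alkylborane of 14 (9α-H) | COC(OC)C[C@]1(COC(=O)CC(C)C)CC[C@H]3C(C)(C)CCC[C@]3(C)[C@H]1CB | intermediate
16 | C11 primary alcohol (9α-H, C11 β) with C15 dimethyl acetal | COC(OC)C[C@]1(COC(=O)CC(C)C)CC[C@H]3C(C)(C)CCC[C@]3(C)[C@H]1CO | intermediate
17 | C11 aldehyde with C15 dimethyl acetal | COC(OC)C[C@]1(COC(=O)CC(C)C)CC[C@H]3C(C)(C)CCC[C@]3(C)[C@H]1C=O | intermediate
18 | allenylboronic acid pinacol ester | C=C=CB1OC(C)(C)C(C)(C)O1 | starting material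
19 | (11S)-homopropargylic alcohol (C11–OH, C12H2–C13≡C16H, C15 dimethyl acetal) | COC(OC)C[C@]1(COC(=O)CC(C)C)CC[C@H]3C(C)(C)CCC[C@]3(C)[C@H]1[C@@H](O)CC#C | intermediate
20 | (11S)-2,3-dihydrofuran-2-yl compound with C15 dimethyl acetal | COC(OC)C[C@]1(COC(=O)CC(C)C)CC[C@H]3C(C)(C)CCC[C@]3(C)[C@H]1[C@@H]4CC=CO4 | intermediate
21 | dihydrofuran methyl enol ether isovalerate (E/Z mixture, key-step precursor) | COC=C[C@]1(COC(=O)CC(C)C)CC[C@H]3C(C)(C)CCC[C@]3(C)[C@H]1[C@@H]4CC=CO4 | intermediate
22 | ring C bis-acetal: C16 methyl acetal, C15 dimethyl acetal | CO[C@H]1O[C@H]2C[C@@H]1[C@@H](C(OC)OC)[C@]1(COC(=O)CC(C)C)CC[C@H]3C(C)(C)CCC[C@]3(C)[C@@H]21 | intermediate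
23 | C16 lactol C15 aldehyde (anomeric mixture) | OC1O[C@H]2C[C@@H]1[C@@H](C=O)[C@]1(COC(=O)CC(C)C)CC[C@H]3C(C)(C)CCC[C@]3(C)[C@@H]21 | intermediate
24 | target CNP0331370.1 (C16 acetal acetate, C15 aldehyde, O-17 isovalerate) | CC(=O)O[C@H]1O[C@H]2C[C@@H]1[C@@H](C=O)[C@]1(COC(=O)CC(C)C)CC[C@H]3C(C)(C)CCC[C@]3(C)[C@@H]21 | target

**Step count and risks**

Total step count: 17. Longest linear sequence: 17 steps, from (+)-sclareolide 1 to 24.

Steps most likely to fail:

Step 15 (anodic coupling). What may go wrong: methanol may capture the radical cation, or the second enol ether may be oxidised, before the C13–C14 bond closes against the axial C17 arm, so that open-chain acetals form and ring C is not built. The fallback closes the same bond by a two-electron, alkyne-based route and sets out from 19. Silylation (t-BuMe2SiOTf, 2,6-lutidine) gives the 11-O-silyl ether F1, and the silyl triflate/amine elimination of step 14 turns its acetal into the methyl enol ether F2. A cationic monovalent gold catalyst (Ph3PAuNTf2, MeOH/CH2Cl2) then activates the alkyne for 6-exo-dig attack by C14 of the enol ether, and methanol captures the C15 oxocarbenium ion, which gives the ring C 13-methylene dimethyl acetal F3. Hydroboration–oxidation with 9-BBN from the α face, away from the axial C11 silyloxy group and C17 arm, gives the 16-alcohol F4, and buffered Dess–Martin oxidation gives the 16-aldehyde F5. Aqueous HF in MeCN removes the silyl group, closes the C16 lactol onto O-11 and hydrolyses the C15 acetal, which returns the route at 23.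

Step 12 (propargylation). What may go wrong: poor facial selectivity, because the catalyst must overrule a hindered aldehyde whose two quaternary flanks differ little, or very slow addition. The fallback sets C11 by reagent-controlled reduction instead of addition and sets out from 17. Barbier propargylation (propargyl bromide, Zn, THF/aq. NH4Cl) gives 19 together with its 11-epimer F6. Buffered Dess–Martin oxidation of the mixture gives the β,γ-ynone F7. CBS reduction ((R)-2-methyl-CBS-oxazaborolidine, catecholborane, −78 °C), in which the C9 side acts as the large group, returns the route at 19.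

Step 7 (monoacylation). What may go wrong: the acyl chloride may not discriminate the two primary allylic hydroxyls, or the ester may migrate between O-17 and O-11. The fallback lets the sigmatropic step set the regiochemistry and sets out from 8. Johnson–Claisen rearrangement of the free diol (MeC(OEt)3, EtCO2H cat., 140 °C) can proceed only through the O-11 ketene acetal, because the O-17 mode would have to build a quaternary C9 next to C10; the resulting hydroxy ester closes to the spiro γ-lactone F8. Aminolysis (MeNHOMe·HCl, AlMe3) gives the hydroxy Weinreb amide F9, and isovaleryl chloride 9 (pyridine, DMAP) gives its ester F10. Cp2Zr(H)Cl in THF reduces the amide to the aldehyde in the presence of the ester, which returns the route at 13.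

Further compounds
F1 | step 15 | 11-O-tert-butyldimethylsilyl ether of 19 | COC(OC)C[C@]1(COC(=O)CC(C)C)CC[C@H]3C(C)(C)CCC[C@]3(C)[C@H]1[C@@H](O[Si](C)(C)C(C)(C)C)CC#C
F2 | step 15 | methyl enol ether of F1 (E/Z mixture) | COC=C[C@]1(COC(=O)CC(C)C)CC[C@H]3C(C)(C)CCC[C@]3(C)[C@H]1[C@@H](O[Si](C)(C)C(C)(C)C)CC#C
F3 | step 15 | ring C 13-methylene compound with C15 dimethyl acetal and 11β-silyloxy group | CC(C)(C)[Si](C)(C)O[C@H]2CC(=C)[C@@H](C(OC)OC)[C@]1(COC(=O)CC(C)C)CC[C@H]3C(C)(C)CCC[C@]3(C)[C@@H]21
F4 | step 15 | 16-alcohol (13α-H) from F3 | CC(C)(C)[Si](C)(C)O[C@H]2C[C@@H](CO)[C@@H](C(OC)OC)[C@]1(COC(=O)CC(C)C)CC[C@H]3C(C)(C)CCC[C@]3(C)[C@@H]21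
F5 | step 15 | 16-aldehyde from F4 | CC(C)(C)[Si](C)(C)O[C@H]2C[C@@H](C=O)[C@@H](C(OC)OC)[C@]1(COC(=O)CC(C)C)CC[C@H]3C(C)(C)CCC[C@]3(C)[C@@H]21
F6 | step 12 | (11R)-homopropargylic alcohol (11-epimer of 19) | COC(OC)C[C@]1(COC(=O)CC(C)C)CC[C@H]3C(C)(C)CCC[C@]3(C)[C@H]1[C@H](O)CC#C
F7 | step 12 | C11 β,γ-ynone | COC(OC)C[C@]1(COC(=O)CC(C)C)CC[C@H]3C(C)(C)CCC[C@]3(C)[C@H]1C(=O)CC#C
F8 | step 7 | spiro γ-lactone (C15 carbonyl to O-17) with C9=C11 methylene | O=C1C[C@]2(CO1)CC[C@H]3C(C)(C)CCC[C@]3(C)C2=C
F9 | step 7 | C15 Weinreb amide with free C17 hydroxyl | CON(C)C(=O)C[C@]1(CO)CC[C@H]3C(C)(C)CCC[C@]3(C)C1=C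
F10 | step 7 | C15 Weinreb amide O-17 isovalerate | CON(C)C(=O)C[C@]1(COC(=O)CC(C)C)CC[C@H]3C(C)(C)CCC[C@]3(C)C1=C
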